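The central cyclopentane (ring B: C1, C5, C6, C7, C11, with C1 the spiro carbon and C11 the CH2 bridge) is cut into an exo-methylene C1=C11 and a three-carbon unit C5–C6–C7 stored as a cyclopropane. A monovalent-rhodium-catalysed intramolecular [3+2] cycloaddition of a lactone-derived, ring-locked 1-alkoxyvinylcyclopropane onto the tethered 1,1-disubstituted alkene forms C1–C5 and C7–C11 at once, closing the cis-fused rings A and B and fixing C1, C5, C6 and C7. The enol ether left on C7 then closes ring C by aldol addition, and its ketone becomes the unsaturated acid by triflation and carbonylation.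

Key step: step 13

Atom labels used throughout (cedrane-type numbering of the core): C1 spiro quaternary carbon; C2 CH–CHO; C3, C4 ring CH2; C5 ring-fusion CH; C6 C(CH3)(CH2OH); C7 bridgehead CH; C8 =C(CO2H); C9 =CH; C10 CH–O–acyl; C11 CH2 bridge. Ring A = C1–C2–C3–C4–C5; ring B = C1, C5, C6, C7, C11; ring C = C1, C11, C7, C8, C9, C10. Tricyclic intermediates carry the configuration of 37 at every centre they share with it.

Assumption: the (R,S)-Josiphos/CuBr·SMe2 catalyst (step 2) is taken, by analogy with its usual sense of induction, to attack the face that gives the (S) centre of 5; if the sense proves opposite, the enantiomeric ligand is used with no other change. Step 11 is written for the dirhodium carboxamidate enantiomer that gives the (1R,5S,6R) lactone 17.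

Step 1
Reactants: 1 1-[(allyloxy)methyl]-4-methoxybenzene; 2 methyl acrylate
Product: 3 methyl (2E)-4-[(4-methoxybenzyl)oxy]but-2-enoate
Conditions: 2 (3 equiv), second-generation Hoveyda–Grubbs catalyst (2 mol%), CH2Cl2, 40 °C
Reagents that add atoms: none
Why: Olefin cross-metathesis of an unhindered terminal alkene with an electron-poor acrylate favours the cross product and should give the E-enoate under thermodynamic control.

Step 2
Reactants: 3 methyl (2E)-4-[(4-methoxybenzyl)oxy]but-2-enoate; 4 but-3-en-1-ylmagnesium bromide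
Product: 5 methyl (3S)-3-{[(4-methoxybenzyl)oxy]methyl}hept-6-enoate
Conditions: CuBr·SMe2 (5 mol%), (R)-1-[(S)-2-(diphenylphosphino)ferrocenyl]ethyldicyclohexylphosphine [(R,S)-Josiphos, 6 mol%], t-BuOMe, −75 °C; NH4Cl (aq)
Reagents that add atoms: none
Why: Copper-catalysed asymmetric conjugate addition of a Grignard reagent to an E-enoate sets the C2 centre of the target by ligand-controlled delivery of the butenyl group to one enoate face.

Step 3
Reactants: 5 methyl (3S)-3-{[(4-methoxybenzyl)oxy]methyl}hept-6-enoate; 6 methacrolein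
Product: 7 methyl (3S,6E)-3-{[(4-methoxybenzyl)oxy]methyl}-7-methyl-8-oxooct-6-enoate
Conditions: 6 (5 equiv), second-generation Hoveyda–Grubbs catalyst (5 mol%), CH2Cl2, 40 °C
Reagents that add atoms: none
Why: Olefin cross-metathesis of the monosubstituted alkene with methacrolein should give the E-trisubstituted enal under thermodynamic control, and because 5 carries only this one alkene no ring-closing pathway is open.

Step 4
Reactants: 7 methyl (3S,6E)-3-{[(4-methoxybenzyl)oxy]methyl}-7-methyl-8-oxooct-6-enoate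
Product: 8 methyl (3S,6E)-8-hydroxy-3-{[(4-methoxybenzyl)oxy]methyl}-7-methyloct-6-enoate
Conditions: NaBH4, CeCl3·7H2O, MeOH, 0 °C
Reagents that add atoms: none
Why: Luche reduction delivers hydride 1,2 to the enal much faster than to the methyl ester and keeps the E-alkene geometry that will become the C5/C6 relationship.

Step 5
Reactants: 8 methyl (3S,6E)-8-hydroxy-3-{[(4-methoxybenzyl)oxy]methyl}-7-methyloct-6-enoate
Product: 9 methyl (3S,6E)-8-[(tert-butyldiphenylsilyl)oxy]-3-{[(4-methoxybenzyl)oxy]methyl}-7-methyloct-6-enoate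
Conditions: TBDPSCl, imidazole, CH2Cl2, rt
Reagents that add atoms: tert-butyldiphenylsilyl chloride, CC(C)(C)[Si](Cl)(c1ccccc1)c1ccccc1
Why: Silyl ether formation masks the primary allylic alcohol through the hydride reduction, the methylenation and the acid-catalysed acetalisation that follow.

Step 6
Reactants: 9 methyl (3S,6E)-8-[(tert-butyldiphenylsilyl)oxy]-3-{[(4-methoxybenzyl)oxy]methyl}-7-methyloct-6-enoate
Product: 10 (3S,6E)-8-[(tert-butyldiphenylsilyl)oxy]-3-{[(4-methoxybenzyl)oxy]methyl}-7-methyloct-6-enal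
Conditions: i-Bu2AlH (1.1 equiv), CH2Cl2, −78 °C; aq. potassium sodium tartrate (KNaC4H4O6)
Reagents that add atoms: none
Why: Partial reduction of a methyl ester at low temperature stops at the tetrahedral aluminate and gives the aldehyde on work-up without touching the β-stereocentre.

Step 7
Reactants: 10 (3S,6E)-8-[(tert-butyldiphenylsilyl)oxy]-3-{[(4-methoxybenzyl)oxy]methyl}-7-methyloct-6-enal
Product: 12 (3S,6E)-8-[(tert-butyldiphenylsilyl)oxy]-3-{[(4-methoxybenzyl)oxy]methyl}-7-methyl-2-methylideneoct-6-enal, via Mannich base 11 (not isolated)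
Conditions: Eschenmoser's salt (CH2=NMe2+ I−), Et3N, CH2Cl2, rt
Reagents that add atoms: N,N-dimethylmethyleneiminium iodide (Eschenmoser's salt), C=[N+](C)C.[I-]
Why: Mannich reaction of the aldehyde enol with the iminium salt followed by β-elimination of dimethylamine (α-methylenation) installs C11 as the exo-methylene, and the weak amine base should not deprotonate the γ-CH of the product.

Step 8
Reactants: 12 (3S,6E)-8-[(tert-butyldiphenylsilyl)oxy]-3-{[(4-methoxybenzyl)oxy]methyl}-7-methyl-2-methylideneoct-6-enal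
Product: 13 tert-butyl{[(2E,6S)-6-(3,3-dimethoxyprop-1-en-2-yl)-7-[(4-methoxybenzyl)oxy]-2-methylhept-2-en-1-yl]oxy}diphenylsilane
Conditions: HC(OMe)3, PPTS (cat.), CH2Cl2, rt
Reagents that add atoms: trimethyl orthoformate, COC(OC)OC
Why: Mild acid-catalysed acetalisation with an orthoester masks the α-substituted acrolein (future C10) before the diazo, carbenoid, titanium and rhodium steps, and the robust TBDPS ether should survive it.

Step 9
Reactants: 13 tert-butyl{[(2E,6S)-6-(3,3-dimethoxyprop-1-en-2-yl)-7-[(4-methoxybenzyl)oxy]-2-methylhept-2-en-1-yl]oxy}diphenylsilane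
Product: 14 (2E,6S)-6-(3,3-dimethoxyprop-1-en-2-yl)-7-[(4-methoxybenzyl)oxy]-2-methylhept-2-en-1-ol
Conditions: Bu4NF, THF, 0 °C to rt; H2O
Reagents that add atoms: none
Why: Fluoride-induced desilylation frees the allylic alcohol without touching the acetal, the PMB ether or either alkene.

Step 10
Reactants: 14 (2E,6S)-6-(3,3-dimethoxyprop-1-en-2-yl)-7-[(4-methoxybenzyl)oxy]-2-methylhept-2-en-1-ol
Product: 16 (2E,6S)-6-(3,3-dimethoxyprop-1-en-2-yl)-7-[(4-methoxybenzyl)oxy]-2-methylhept-2-en-1-yl diazoacetate, via tosylhydrazone ester 15 (not isolated)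
Conditions: TsNHN=CHCOCl, PhNMe2, CH2Cl2, 0 °C; then Et3N
Reagents that add atoms: 2-[(4-methylphenyl)sulfonylhydrazono]acetyl chloride, Cc1ccc(cc1)S(=O)(=O)NN=CC(Cl)=O
Why: O-acylation followed by base-induced loss of p-toluenesulfinate (Bamford–Stevens-type fragmentation) is a standard one-pot entry to allylic diazoacetates and tolerates the acetal and both alkenes.

Step 11
Reactants: 16 (2E,6S)-6-(3,3-dimethoxyprop-1-en-2-yl)-7-[(4-methoxybenzyl)oxy]-2-methylhept-2-en-1-yl diazoacetate
Product: 17 (1R,5S,6R)-6-{(3S)-3-(3,3-dimethoxyprop-1-en-2-yl)-4-[(4-methoxybenzyl)oxy]butyl}-5-methyl-3-oxabicyclo[3.1.0]hexan-2-one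
Conditions: dirhodium tetrakis[methyl 2-oxo-1-(3-phenylpropanoyl)imidazolidine-4-carboxylate], Rh2(MPPIM)4 (1 mol%; single enantiomer, chosen to give 17), CH2Cl2, 40 °C, slow addition
Reagents that add atoms: none
Why: Intramolecular cyclopropanation of an allylic diazoacetate by a chiral dirhodium carboxamidate is stereospecific for the E-alkene (tether on C5 exo, C8 and the C6–CH2O cis by ring fusion) and the catalyst selects the alkene face, so C5, C6 and C7 are set, with the wrong-face product being a separable diastereomer because C2 is already fixed.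

Step 12
Reactants: 17 (1R,5S,6R)-6-{(3S)-3-(3,3-dimethoxyprop-1-en-2-yl)-4-[(4-methoxybenzyl)oxy]butyl}-5-methyl-3-oxabicyclo[3.1.0]hexan-2-one
Product: 18 (1R,5S,6R)-6-{(3S)-3-(3,3-dimethoxyprop-1-en-2-yl)-4-[(4-methoxybenzyl)oxy]butyl}-5-methyl-2-methylidene-3-oxabicyclo[3.1.0]hexane
Conditions: Cp2TiMe2, toluene, 70 °C, dark
Reagents that add atoms: dimethyltitanocene (Petasis reagent), [CH3-].[CH3-].[Ti+4].c1cc[cH-]c1.c1cc[cH-]c1
Why: Petasis methylenation turns the lactone carbonyl (C8) into an exocyclic enol ether without acid or strong base, giving a 1-alkoxyvinylcyclopropane whose vinyl group is locked in a five-membered ring.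

Step 13
Reactants: 18 (1R,5S,6R)-6-{(3S)-3-(3,3-dimethoxyprop-1-en-2-yl)-4-[(4-methoxybenzyl)oxy]butyl}-5-methyl-2-methylidene-3-oxabicyclo[3.1.0]hexane
Product: 19 [3+2] cycloadduct: cis-fused rings A and B with a 2-methylideneoxolane fused across C6–C7 (O–CH2 on C6, C8 on C7), C1–CH(OMe)2 on the face of H5, C2–CH2OPMB trans to it, C6–CH3 cis to C4
Conditions: [Rh(CO)2Cl]2 (5 mol%), toluene, 100 °C
Reagents that add atoms: none
Why: Monovalent rhodium adds oxidatively to the C5–C7 cyclopropane bond of 18 to give a σ-alkyl(C5)/π-allyl(C7–C8–C9) trivalent rhodium species, the tethered C1=C11 alkene inserts into Rh–C5 (bond C1–C5), and C–C reductive elimination joins C11 to the allyl terminus C7. The closest known reaction type is the [Rh(CO)2Cl]2-catalysed intramolecular [3+2] cycloaddition of trans-2-ene-vinylcyclopropanes to cis-bicyclo[3.3.0]octanes, and vinylcyclopropanes carrying oxygen on the vinyl group are established partners in rhodium-catalysed cyclopropane openings. Ring A closes by a 5-exo-trig carbometalation and ring B by reductive elimination from a six-membered rhodacycle. C5, C6 and C7 keep the cyclopropane configuration (C1 replaces C7 on C5 and C11 replaces C5 on C7, both with retention), C1 is fixed by the obligatory cis fusion of the two five-membered rings, and C2 is a spectator. The step needs [3+2] instead of [5+2] closure and cleavage of C5–C7 instead of C6–C7: the enol-ether ring locks the allyl unit so that bonding at C9 would require an E-cycloheptene, and the C6–C7 bond lies in the plane of that ring, orthogonal to the π-system, whereas C5–C7 overlaps with it. After insertion the rhodium-bound C11 is attached to the quaternary C1, so β-hydride elimination cannot compete with the ring-closing reductive elimination.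

Step 14
Reactants: 19 [3+2] cycloadduct
Product: 21 ring-C-closed keto diol (C8 ketone; C10 equatorial OH; free C6–CH2OH; C2–CH2OPMB), via keto aldehyde 20 (not isolated)
Conditions: 1 M HCl, THF, rt; then K2CO3, MeOH, rt
Reagents that add atoms: water, O
Why: Aqueous acid hydrolyses the enol ether to the C7 methyl ketone (freeing the C6–CH2OH) and the acetal to the non-enolisable C10 aldehyde, and base then drives a reversible intramolecular aldol addition of the methyl carbon C9 to C10 that closes ring C and should place the C10 hydroxyl equatorial, anti to the C11 bridge, under thermodynamic control, only the C7 epimer with the acetyl group cis to the aldehyde being able to cyclise.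

Step 15
Reactants: 21 ring-C-closed keto diol
Product: 22 C6–CH2OTBS ether of 21
Conditions: TBSCl, imidazole, DMF, 0 °C
Reagents that add atoms: tert-butyldimethylsilyl chloride, CC(C)(C)[Si](C)(C)Cl
Why: Silylation distinguishes the primary C6 carbinol from the hindered secondary C10 alcohol on steric grounds and removes the hemiketal equilibrium with the C8 ketone.

Step 16
Reactants: 23 7-bromoheptan-1-ol
Product: 24 [(7-bromoheptyl)oxy](tert-butyl)dimethylsilane
Conditions: TBSCl, imidazole, CH2Cl2, rt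
Reagents that add atoms: tert-butyldimethylsilyl chloride, CC(C)(C)[Si](C)(C)Cl
Why: Standard silylation of a primary alcohol protects the future ω-hydroxyl of the side chain.

Step 17
Reactants: 24 [(7-bromoheptyl)oxy](tert-butyl)dimethylsilane
Product: 25 {7-[(tert-butyldimethylsilyl)oxy]heptyl}triphenylphosphonium bromide
Conditions: PPh3, MeCN, reflux
Reagents that add atoms: triphenylphosphine, c1ccc(cc1)P(c1ccccc1)c1ccccc1
Why: SN2 quaternisation of triphenylphosphine by a primary bromide gives the Wittig salt.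

Step 18
Reactants: 25 {7-[(tert-butyldimethylsilyl)oxy]heptyl}triphenylphosphonium bromide; 26 methyl 9-oxononanoate
Product: 28 methyl (9Z)-16-[(tert-butyldimethylsilyl)oxy]hexadec-9-enoate, via phosphonium ylide 27 (not isolated)
Conditions: NaN(SiMe3)2, THF, −78 °C; then 26, −78 °C to rt
Reagents that add atoms: none
Why: A lithium-free Wittig reaction of a non-stabilised ylide with an aldehyde is kinetically Z-selective and should leave the methyl ester untouched at low temperature.

Step 19
Reactants: 28 methyl (9Z)-16-[(tert-butyldimethylsilyl)oxy]hexadec-9-enoate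
Product: 29 (9Z)-16-[(tert-butyldimethylsilyl)oxy]hexadec-9-enoic acid
Conditions: LiOH, THF/MeOH/H2O, rt; then HCl to pH 4
Reagents that add atoms: lithium hydroxide, [Li+].[OH-]
Why: Saponification of the methyl ester proceeds without loss of the primary TBS ether or isomerisation of the Z-alkene.

Step 20
Reactants: 22 C6–CH2OTBS ether of 21; 29 (9Z)-16-[(tert-butyldimethylsilyl)oxy]hexadec-9-enoic acid
Product: 31 C10 ester of 22 with acid 29 (C8 ketone retained), via mixed anhydride 30 (not isolated)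
Conditions: 2,4,6-trichlorobenzoyl chloride, Et3N, THF, rt; then 22, DMAP, toluene, rt
Reagents that add atoms: none
Why: Yamaguchi esterification through the mixed anhydride acylates hindered secondary alcohols under mild base, and the equatorial C10–O bond is poorly aligned with the C8 enol π-system, which should disfavour elimination from the β-acyloxy ketone.

Step 21
Reactants: 31 C10 ester of 22 with acid 29
Product: 33 C8–C9 enol triflate of 31, via potassium enolate 32 (not isolated)
Conditions: KN(SiMe3)2, THF, −78 °C; then Comins' reagent, −78 °C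
Reagents that add atoms: N-(5-chloropyridin-2-yl)-1,1,1-trifluoro-N-[(trifluoromethyl)sulfonyl]methanesulfonamide (Comins' reagent), FC(F)(F)S(=O)(=O)N(c1ccc(Cl)cn1)S(=O)(=O)C(F)(F)F
Why: Kinetic deprotonation can only occur at C9 because C7 is a bridgehead, the ketone is far more acidic than the ester α-CH2, and O-sulfonylation at −78 °C should outrun E1cB loss of the equatorial C10 acyloxy group.

Step 22
Reactants: 33 C8–C9 enol triflate
Product: 34 C8 carboxylic acid with the C8=C9 double bond (C10 ester; C6–CH2OTBS; C2–CH2OPMB)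
Conditions: Pd(OAc)2 (10 mol%), 1,3-bis(diphenylphosphino)propane, Et3N, CO (1 atm), DMF/H2O, 50 °C
Reagents that add atoms: carbon monoxide, [C-]#[O+]; water, O
Why: Palladium-catalysed hydroxycarbonylation of an enol triflate (oxidative addition to zerovalent palladium, CO insertion, hydrolysis of the acylpalladium) gives the α,β-unsaturated acid directly, with the double bond fixed at C8=C9 by the triflate.

Step 23
Reactants: 34 C8 carboxylic acid
Product: 35 C2–CH2OH acid (PMB removed)
Conditions: DDQ, CH2Cl2/pH 7 buffer, 0 °C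
Reagents that add atoms: none
Why: Oxidative PMB ether cleavage by DDQ via the benzylic oxocarbenium ion leaves the silyl ethers, the ester, the acid and the isolated Z-alkene untouched.

Step 24
Reactants: 35 C2–CH2OH acid
Product: 36 C2 aldehyde bis-TBS ether
Conditions: Dess–Martin periodinane, CH2Cl2, 0 °C to rt
Reagents that add atoms: none
Why: Dess–Martin oxidation converts the only free alcohol into the C2 aldehyde under non-basic conditions that should not epimerise the α-centre.

Step 25
Reactants: 36 C2 aldehyde bis-TBS ether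
Product: 37 target, the C10 (9Z)-16-hydroxyhexadec-9-enoate of the tricyclic hydroxy aldehyde acid
Conditions: HF·pyridine, THF/pyridine, 0 °C to rt
Reagents that add atoms: none
Why: Fluoride cleavage of both primary TBS ethers under mildly acidic conditions spares the C10 ester, the aldehyde α-centre and the Z-alkene.

Compound list
1 | 1-[(allyloxy)methyl]-4-methoxybenzene | C=CCOCc1ccc(OC)cc1 | starting material
2 | methyl acrylate | C=CC(=O)OC | starting material
3 | methyl (2E)-4-[(4-methoxybenzyl)oxy]but-2-enoate | COC(=O)/C=C/COCc1ccc(OC)cc1 | intermediate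
4 | but-3-en-1-ylmagnesium bromide | C=CCC[Mg]Br | starting material
5 | methyl (3S)-3-{[(4-methoxybenzyl)oxy]methyl}hept-6-enoate | C=CCC[C@H](COCc1ccc(OC)cc1)CC(=O)OC | intermediate
6 | methacrolein | CC(=C)C=O | starting material
7 | methyl (3S,6E)-3-{[(4-methoxybenzyl)oxy]methyl}-7-methyl-8-oxooct-6-enoate | O=C/C(C)=C/CC[C@H](COCc1ccc(OC)cc1)CC(=O)OC | intermediate
8 | methyl (3S,6E)-8-hydroxy-3-{[(4-methoxybenzyl)oxy]methyl}-7-methyloct-6-enoate | OC/C(C)=C/CC[C@H](COCc1ccc(OC)cc1)CC(=O)OC | intermediate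
9 | methyl (3S,6E)-8-[(tert-butyldiphenylsilyl)oxy]-3-{[(4-methoxybenzyl)oxy]methyl}-7-methyloct-6-enoate | CC(C)(C)[Si](c1ccccc1)(c1ccccc1)OC/C(C)=C/CC[C@H](COCc1ccc(OC)cc1)CC(=O)OC | intermediate
10 | (3S,6E)-8-[(tert-butyldiphenylsilyl)oxy]-3-{[(4-methoxybenzyl)oxy]methyl}-7-methyloct-6-enal | CC(C)(C)[Si](c1ccccc1)(c1ccccc1)OC/C(C)=C/CC[C@H](COCc1ccc(OC)cc1)CC=O | intermediate
11 | Mannich base: (3S,6E)-8-[(tert-butyldiphenylsilyl)oxy]-2-[(dimethylamino)methyl]-3-{[(4-methoxybenzyl)oxy]methyl}-7-methyloct-6-enal, both C2 epimers (not isolated) | CC(C)(C)[Si](c1ccccc1)(c1ccccc1)OC/C(C)=C/CC[C@H](COCc1ccc(OC)cc1)C(CN(C)C)C=O | intermediate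
12 | (3S,6E)-8-[(tert-butyldiphenylsilyl)oxy]-3-{[(4-methoxybenzyl)oxy]methyl}-7-methyl-2-methylideneoct-6-enal | CC(C)(C)[Si](c1ccccc1)(c1ccccc1)OC/C(C)=C/CC[C@H](COCc1ccc(OC)cc1)C(=C)C=O | intermediate
13 | tert-butyl{[(2E,6S)-6-(3,3-dimethoxyprop-1-en-2-yl)-7-[(4-methoxybenzyl)oxy]-2-methylhept-2-en-1-yl]oxy}diphenylsilane | CC(C)(C)[Si](c1ccccc1)(c1ccccc1)OC/C(C)=C/CC[C@H](COCc1ccc(OC)cc1)C(=C)C(OC)OC | intermediate
14 | (2E,6S)-6-(3,3-dimethoxyprop-1-en-2-yl)-7-[(4-methoxybenzyl)oxy]-2-methylhept-2-en-1-ol | OC/C(C)=C/CC[C@H](COCc1ccc(OC)cc1)C(=C)C(OC)OC | intermediate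
15 | 2-[(4-methylphenyl)sulfonylhydrazono]acetate ester of 14 (not isolated) | Cc1ccc(cc1)S(=O)(=O)NN=CC(=O)OC/C(C)=C/CC[C@H](COCc1ccc(OC)cc1)C(=C)C(OC)OC | intermediate
16 | diazoacetate ester of 14 | [N-]=[N+]=CC(=O)OC/C(C)=C/CC[C@H](COCc1ccc(OC)cc1)C(=C)C(OC)OC | intermediate
17 | (1R,5S,6R)-6-{(3S)-3-(3,3-dimethoxyprop-1-en-2-yl)-4-[(4-methoxybenzyl)oxy]butyl}-5-methyl-3-oxabicyclo[3.1.0]hexan-2-one | C[C@@]1(COC2=O)[C@H]2[C@H]1CC[C@H](COCc3ccc(OC)cc3)C(=C)C(OC)OC | intermediate
18 | (1R,5S,6R)-6-{(3S)-3-(3,3-dimethoxyprop-1-en-2-yl)-4-[(4-methoxybenzyl)oxy]butyl}-5-methyl-2-methylidene-3-oxabicyclo[3.1.0]hexane | C[C@@]1(COC2=C)[C@H]2[C@H]1CC[C@H](COCc3ccc(OC)cc3)C(=C)C(OC)OC | intermediate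
19 | [3+2] cycloadduct: rings A and B cis-fused, 2-methylideneoxolane fused across C6–C7, C1–CH(OMe)2, C2–CH2OPMB | C[C@@]1(COC2=C)[C@H]2C[C@@]3(C(OC)OC)[C@@H](COCc4ccc(OC)cc4)CC[C@@H]13 | intermediate
20 | keto aldehyde: C7 acetyl, C1 formyl, C6–CH2OH, C2–CH2OPMB on the A/B bicycle (not isolated; in equilibrium with its hemiketal) | C[C@@]1(CO)[C@H](C(C)=O)C[C@@]2(C=O)[C@@H](COCc3ccc(OC)cc3)CC[C@@H]12 | intermediate
21 | tricyclic keto diol: C8 ketone, C10 equatorial OH, C6–CH2OH, C2–CH2OPMB | C[C@@]1(CO)[C@H]2C[C@@]3([C@@H](O)CC2=O)[C@@H](COCc4ccc(OC)cc4)CC[C@@H]13 | intermediate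
22 | C6–CH2OTBS ether of 21 | C[C@@]1(CO[Si](C)(C)C(C)(C)C)[C@H]2C[C@@]3([C@@H](O)CC2=O)[C@@H](COCc4ccc(OC)cc4)CC[C@@H]13 | intermediate
23 | 7-bromoheptan-1-ol | OCCCCCCCBr | starting material
24 | [(7-bromoheptyl)oxy](tert-butyl)dimethylsilane | CC(C)(C)[Si](C)(C)OCCCCCCCBr | intermediate
25 | {7-[(tert-butyldimethylsilyl)oxy]heptyl}triphenylphosphonium bromide | CC(C)(C)[Si](C)(C)OCCCCCCC[P+](c1ccccc1)(c1ccccc1)c1ccccc1.[Br-] | intermediate
26 | methyl 9-oxononanoate | COC(=O)CCCCCCCC=O | starting material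
27 | {7-[(tert-butyldimethylsilyl)oxy]heptylidene}triphenylphosphorane (not isolated) | CC(C)(C)[Si](C)(C)OCCCCCCC=P(c1ccccc1)(c1ccccc1)c1ccccc1 | intermediate
28 | methyl (9Z)-16-[(tert-butyldimethylsilyl)oxy]hexadec-9-enoate | COC(=O)CCCCCCC/C=C\CCCCCCO[Si](C)(C)C(C)(C)C | intermediate
29 | (9Z)-16-[(tert-butyldimethylsilyl)oxy]hexadec-9-enoic acid | OC(=O)CCCCCCC/C=C\CCCCCCO[Si](C)(C)C(C)(C)C | intermediate
30 | mixed anhydride of 29 with 2,4,6-trichlorobenzoic acid (not isolated) | O=C(OC(=O)CCCCCCC/C=C\CCCCCCO[Si](C)(C)C(C)(C)C)c1c(Cl)cc(Cl)cc1Cl | intermediate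
31 | C10 ester of 22 with 29 (C8 ketone) | C[C@@]1(CO[Si](C)(C)C(C)(C)C)[C@H]2C[C@@]3([C@@H](OC(=O)CCCCCCC/C=C\CCCCCCO[Si](C)(C)C(C)(C)C)CC2=O)[C@@H](COCc4ccc(OC)cc4)CC[C@@H]13 | intermediate
32 | potassium C8–C9 enolate of 31 (not isolated) | C[C@@]1(CO[Si](C)(C)C(C)(C)C)[C@H]2C[C@@]3([C@@H](OC(=O)CCCCCCC/C=C\CCCCCCO[Si](C)(C)C(C)(C)C)C=C2[O-])[C@@H](COCc4ccc(OC)cc4)CC[C@@H]13.[K+] | intermediate
33 | C8–C9 enol triflate | C[C@@]1(CO[Si](C)(C)C(C)(C)C)[C@H]2C[C@@]3([C@@H](OC(=O)CCCCCCC/C=C\CCCCCCO[Si](C)(C)C(C)(C)C)C=C2OS(=O)(=O)C(F)(F)F)[C@@H](COCc4ccc(OC)cc4)CC[C@@H]13 | intermediate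
34 | C8 carboxylic acid (C8=C9), C2–CH2OPMB, two TBS ethers | C[C@@]1(CO[Si](C)(C)C(C)(C)C)[C@H]2C[C@@]3([C@@H](OC(=O)CCCCCCC/C=C\CCCCCCO[Si](C)(C)C(C)(C)C)C=C2C(=O)O)[C@@H](COCc4ccc(OC)cc4)CC[C@@H]13 | intermediate
35 | C2–CH2OH acid, two TBS ethers | C[C@@]1(CO[Si](C)(C)C(C)(C)C)[C@H]2C[C@@]3([C@@H](OC(=O)CCCCCCC/C=C\CCCCCCO[Si](C)(C)C(C)(C)C)C=C2C(=O)O)[C@@H](CO)CC[C@@H]13 | intermediate
36 | C2 aldehyde acid, two TBS ethers | C[C@@]1(CO[Si](C)(C)C(C)(C)C)[C@H]2C[C@@]3([C@@H](OC(=O)CCCCCCC/C=C\CCCCCCO[Si](C)(C)C(C)(C)C)C=C2C(=O)O)[C@@H](C=O)CC[C@@H]13 | intermediate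
37 | target (CNP0148862.2) | C[C@@]1(CO)[C@H]2C[C@@]3([C@@H](OC(=O)CCCCCCC/C=C\CCCCCCO)C=C2C(=O)O)[C@@H](C=O)CC[C@@H]13 | target

Total step count: 25. Longest linear sequence: 21 steps (steps 1–15 and 20–25); steps 16–19 make the side-chain acid in a separate branch.

The three steps most likely to fail

First, step 13. The exocyclic enol ether of 18 may be hydrolysed or isomerised, or its oxygen may tie up the rhodium centre, before the metal inserts into the C5–C7 bond at 100 °C, so that the cycloaddition stalls. The fallback takes the oxygen out of the metal step and uses the plain vinylcyclopropane on which this [3+2] cycloaddition is established; it sets out from compound 17 and comes back to the route at compound 21. i-Bu2AlH in CH2Cl2 at −78 °C reduces the lactone to lactol F1, Ph3P=CH2 in THF opens it by Wittig methylenation to vinylcyclopropyl carbinol F2, and [Rh(CO)2Cl]2 in toluene at 80 °C closes rings A and B with the same stereochemical course to give C7-vinyl cycloadduct F3. Wacker oxidation (PdCl2, CuCl, O2, DMF/H2O) then converts the vinyl group into the C7 acetyl group of methyl ketone F4, which on treatment with 1 M HCl in THF and then K2CO3 in MeOH gives 21 through 20.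

Second, step 21. Enolisation of the β-acyloxy ketone may be followed by elimination of the C10 carboxylate before O-sulfonylation, which would destroy the ester and the C10 centre. The fallback attaches the side chain only after the acid carbon is in place; it sets out from compound 22 and comes back to the route at compound 34. TESOTf/2,6-lutidine at −78 °C gives C10 triethylsilyl ether F5, and KN(SiMe3)2 followed by Comins' reagent gives silyloxy enol triflate F6, in which the silyloxy group is a far poorer leaving group. Pd(OAc)2/dppp, CO, allyl alcohol and Et3N give allyl ester F7, PPTS in MeOH removes only the secondary triethylsilyl group to give hydroxy allyl ester F8, Yamaguchi esterification with 29 through 30 gives diester F9, and Pd(PPh3)4/pyrrolidine cleaves the allyl ester to 34.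

Third, step 14. Under the basic, equilibrating conditions the aldol may dehydrate to the C9=C10 enone, or the C10 aldehyde may be held as a lactol by the free C6 carbinol, so that ring C does not close cleanly. The fallback runs a kinetic boron aldol on a protected substrate; it sets out from compound 19 and comes back to the route at compound 22. Acid hydrolysis alone (1 M HCl, THF) gives 20, which is isolated, and TBSCl/imidazole gives silyl ether keto aldehyde F10. Bu2BOTf/i-Pr2NEt in CH2Cl2 at −78 °C enolises the methyl ketone to dibutylboron enolate F11, which adds intramolecularly to the C10 aldehyde and on buffered oxidative work-up gives 22.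

Further compounds
F1 | step 13 | lactol from 17 (both anomers) | C[C@@]1(COC2O)[C@H]2[C@H]1CC[C@H](COCc3ccc(OC)cc3)C(=C)C(OC)OC
F2 | step 13 | vinylcyclopropyl carbinol (C7 vinyl cis to C6–CH2OH, C5 side chain trans to the vinyl group) | C[C@@]1(CO)[C@H](C=C)[C@H]1CC[C@H](COCc2ccc(OC)cc2)C(=C)C(OC)OC
F3 | step 13 | C7-vinyl cycloadduct (rings A and B cis-fused, C1–CH(OMe)2, C6–CH2OH, C2–CH2OPMB) | C[C@@]1(CO)[C@H](C=C)C[C@@]2(C(OC)OC)[C@@H](COCc3ccc(OC)cc3)CC[C@@H]12
F4 | step 13 | methyl ketone (C7 acetyl, C1–CH(OMe)2, C6–CH2OH, C2–CH2OPMB) | C[C@@]1(CO)[C@H](C(C)=O)C[C@@]2(C(OC)OC)[C@@H](COCc3ccc(OC)cc3)CC[C@@H]12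
F5 | step 21 | C10 triethylsilyl ether of 22 | C[C@@]1(CO[Si](C)(C)C(C)(C)C)[C@H]2C[C@@]3([C@@H](O[Si](CC)(CC)CC)CC2=O)[C@@H](COCc4ccc(OC)cc4)CC[C@@H]13
F6 | step 21 | silyloxy enol triflate (C10–OTES) | C[C@@]1(CO[Si](C)(C)C(C)(C)C)[C@H]2C[C@@]3([C@@H](O[Si](CC)(CC)CC)C=C2OS(=O)(=O)C(F)(F)F)[C@@H](COCc4ccc(OC)cc4)CC[C@@H]13
F7 | step 21 | allyl ester (C8 allyl ester, C10–OTES) | C[C@@]1(CO[Si](C)(C)C(C)(C)C)[C@H]2C[C@@]3([C@@H](O[Si](CC)(CC)CC)C=C2C(=O)OCC=C)[C@@H](COCc4ccc(OC)cc4)CC[C@@H]13
F8 | step 21 | hydroxy allyl ester (C10–OH) | C[C@@]1(CO[Si](C)(C)C(C)(C)C)[C@H]2C[C@@]3([C@@H](O)C=C2C(=O)OCC=C)[C@@H](COCc4ccc(OC)cc4)CC[C@@H]13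
F9 | step 21 | diester (C10 side-chain ester, C8 allyl ester) | C[C@@]1(CO[Si](C)(C)C(C)(C)C)[C@H]2C[C@@]3([C@@H](OC(=O)CCCCCCC/C=C\CCCCCCO[Si](C)(C)C(C)(C)C)C=C2C(=O)OCC=C)[C@@H](COCc4ccc(OC)cc4)CC[C@@H]13
F10 | step 14 | silyl ether keto aldehyde (C6–CH2OTBS) | C[C@@]1(CO[Si](C)(C)C(C)(C)C)[C@H](C(C)=O)C[C@@]2(C=O)[C@@H](COCc3ccc(OC)cc3)CC[C@@H]12
F11 | step 14 | dibutylboron enolate of F10 | C[C@@]1(CO[Si](C)(C)C(C)(C)C)[C@H](C(=C)OB(CCCC)CCCC)C[C@@]2(C=O)[C@@H](COCc3ccc(OC)cc3)CC[C@@H]12
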